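**Retrosynthetic overview**
1. Feature: C6'' of unit 2 lies between O5'' and O7'' and para to O1''. Without ring C, ring A of unit 2 is therefore a 2,4,6-trihydroxyphenyl group on C8 of unit 1. This group is symmetric about the C8–C6'' axis, with two equivalent CH carbons (future C4a''/C8'') and one unhindered oxygen (future O1'').
2. Endgame: 7''-OH, the only hydroxyl not hydrogen-bonded to a C4 carbonyl, is methylated. The 5-, 7- and 4'''-O-benzyl groups are then hydrogenolysed.
3. Key disconnection: ring C of unit 2 (C4''–C4a'' and O1''–C2'') is cut by an acid-free thermal Mentzer condensation of the arylphloroglucinol with ethyl 4-benzyloxybenzoylacetate. This reagent also brings in ring B of unit 2.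
4. The C8–C6'' bond is made earlier by Suzuki–Miyaura coupling of 8-iodo-5,7-di-O-benzylacacetin with a tris(methoxymethyl)-protected phloroglucinol boronate, followed by MOM removal.
5. Ring order: rings A, B and C of unit 1 are bought as acacetin. Ring A of unit 2 is bought as phloroglucinol and attached. Ring C of unit 2 is the only ring built.

Key step: step 8

Assumption: the target SMILES carries no axial descriptor and has no stereocentre, so the compound is made as the racemate about the hindered C8–C6'' axis.

**Step 1**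
Reactants: 1 acacetin (5,7-dihydroxy-4'-methoxyflavone)
Product: 2 5,7-bis(benzyloxy)-4'-methoxyflavone
Conditions: BnBr (3 equiv), K2CO3 (4 equiv), DMF, 80 °C
Reagents that add atoms: benzyl bromide, BrCc1ccccc1
Why: Williamson etherification in which the acidic 7-OH reacts first and heat with excess base and bromide also alkylates the hydrogen-bonded 5-OH, while the 4'-methyl ether and the pyranone are inert.

**Step 2**
Reactants: 2 5,7-bis(benzyloxy)-4'-methoxyflavone
Product: 3 5,7-bis(benzyloxy)-8-iodo-4'-methoxyflavone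
Conditions: NIS (1.2 equiv), DMF, rt to 50 °C, dark
Reagents that add atoms: N-iodosuccinimide, O=C1CCC(=O)N1I
Why: Electrophilic aromatic iodination of the most electron-rich ring, in which C6 is walled in by two benzyloxy groups once both oxygens are alkylated, so iodine enters at C8 between 7-OBn and the tied-back ring oxygen, the usual outcome for 5,7-dialkoxyflavones.

**Step 3**
Reactants: 4 phloroglucinol (benzene-1,3,5-triol)
Product: 5 1,3,5-tris(methoxymethoxy)benzene
Conditions: NaH (3.6 equiv), MOMCl (3.6 equiv), DMF, 0 °C to rt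
Reagents that add atoms: chloromethyl methyl ether, COCCl
Why: Williamson-type alkylation with a hard, oxocarbenium-like electrophile, which takes the phloroglucinol anion at oxygen rather than at carbon.

**Step 4**
Reactants: 5 1,3,5-tris(methoxymethoxy)benzene
Product: 7 2-[2,4,6-tris(methoxymethoxy)phenyl]-4,4,5,5-tetramethyl-1,3,2-dioxaborolane, via 2,4,6-tris(methoxymethoxy)phenyllithium 6 (not isolated)
Conditions: n-BuLi (1.05 equiv), THF, 0 °C; iPrOBpin (1.3 equiv), −78 °C to rt; aq NH4Cl
Reagents that add atoms: 2-isopropoxy-4,4,5,5-tetramethyl-1,3,2-dioxaborolane, CC(C)OB1OC(C)(C)C(C)(C)O1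
Why: Directed ortho-metalation, in which every ring CH lies between two chelating OMOM groups and all three are equivalent, so a single aryllithium forms and is trapped at boron.

**Step 5**
Reactants: 3 5,7-bis(benzyloxy)-8-iodo-4'-methoxyflavone; 7 2-[2,4,6-tris(methoxymethoxy)phenyl]-4,4,5,5-tetramethyl-1,3,2-dioxaborolane (1.8 equiv)
Product: 8 5,7-bis(benzyloxy)-4'-methoxy-8-[2,4,6-tris(methoxymethoxy)phenyl]flavone
Conditions: Pd(OAc)2 (5 mol %), SPhos (2-dicyclohexylphosphino-2',6'-dimethoxybiphenyl, 10 mol %), K3PO4 (3 equiv), toluene–H2O, 100 °C, argon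
Reagents that add atoms: none
Why: Suzuki–Miyaura coupling in which the bulky electron-rich biarylphosphine keeps monoligated zerovalent palladium active enough for oxidative addition to the hindered iodide and for reductive elimination to a biaryl whose four ortho substituents are all small oxygen groups.

**Step 6**
Reactants: 8 5,7-bis(benzyloxy)-4'-methoxy-8-[2,4,6-tris(methoxymethoxy)phenyl]flavone
Product: 9 5,7-bis(benzyloxy)-4'-methoxy-8-(2,4,6-trihydroxyphenyl)flavone
Conditions: aq HCl (3 M, cat.), ethane-1,2-dithiol (5 equiv), MeOH–THF, 45 °C, argon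
Reagents that add atoms: none
Why: Acid-catalysed acetal cleavage removes the three MOM groups under conditions that leave aryl benzyl ethers alone, and the dithiol binds the released C1 electrophile as 1,3-dithiolane before it can alkylate the very nucleophilic free ring.

**Step 7**
Reactants: 10 4'-benzyloxyacetophenone; 11 diethyl carbonate (3 equiv)
Product: 12 ethyl 3-(4-benzyloxyphenyl)-3-oxopropanoate
Conditions: NaH (2.5 equiv), THF, reflux; aq HCl
Reagents that add atoms: none
Why: Crossed Claisen condensation of the ketone enolate with a non-enolisable carbonate, driven by irreversible deprotonation of the β-ketoester formed.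

**Step 8**
Reactants: 9 5,7-bis(benzyloxy)-4'-methoxy-8-(2,4,6-trihydroxyphenyl)flavone; 12 ethyl 3-(4-benzyloxyphenyl)-3-oxopropanoate (2.5 equiv, in portions)
Product: 15 5,7-bis(benzyloxy)-8-[2-(4-benzyloxyphenyl)-5,7-dihydroxy-4-oxo-4H-chromen-6-yl]-2-(4-methoxyphenyl)-4H-chromen-4-one, via 4-benzyloxybenzoylketene 13 (not isolated), via C-aroylacetylated triol 14 (not isolated)
Conditions: Ph2O, 235–245 °C, argon sweep (EtOH and H2O distilled out), no acid, no base
Reagents that add atoms: none
Why: Above about 230 °C 12 loses ethanol to give aroylketene 13, whose ketene carbon acylates one of the two equivalent, strongly nucleophilic CH carbons of the phloroglucinol ring (O-acylation is reversible at this temperature and drains back through 13), which forms C4''–C4a'' in diketone 14. The hydroxyl para to the biaryl axis then adds to the aryl ketone of 14 in a 6-exo-trig closure, and loss of water forms O1''–C2'' and the aromatic pyranone ring C of unit 2. This is the Mentzer pyrone synthesis, the acid-free thermal condensation of phloroglucinols with aroylacetates to 5,7-dihydroxyflavones, applied here to a C-aryl phloroglucinol. Chromone rather than 4-arylcoumarin is needed, and the absence of acid secures it, because the Pechmann pathway requires the aryl ketone to be activated for attack by the ring carbon, whereas in the neutral melt the ketene carbon is the only strong electrophile. Closure by the para hydroxyl rather than by the one beside the axis is needed, and it is favoured because the latter is buttressed by the orthogonal unit 1 (7-OBn and O1 above and below it) into the hydrogen bond with the new C4'' carbonyl and would have to press ring B of unit 2 against unit 1, so the linkage becomes C6''. No stereocentre is formed, the C8–C6'' axis becomes stereogenic here and arises as a racemate, and a second annulation is not expected because the new carbonyl deactivates the remaining C8''–H.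

**Step 9**
Reactants: 15 5,7-bis(benzyloxy)-8-[2-(4-benzyloxyphenyl)-5,7-dihydroxy-4-oxo-4H-chromen-6-yl]-2-(4-methoxyphenyl)-4H-chromen-4-one
Product: 16 5,7-bis(benzyloxy)-8-[2-(4-benzyloxyphenyl)-5-hydroxy-7-methoxy-4-oxo-4H-chromen-6-yl]-2-(4-methoxyphenyl)-4H-chromen-4-one
Conditions: MeI (1.05 equiv), K2CO3 (1.2 equiv), DMF, rt
Reagents that add atoms: iodomethane, CI
Why: Selective Williamson methylation, since 7''-OH is a vinylogous acid and the only hydroxyl not locked in a hydrogen bond to a C4 carbonyl, so one equivalent of electrophile is taken up there while 5''-OH stays untouched.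

**Step 10**
Reactants: 16 5,7-bis(benzyloxy)-8-[2-(4-benzyloxyphenyl)-5-hydroxy-7-methoxy-4-oxo-4H-chromen-6-yl]-2-(4-methoxyphenyl)-4H-chromen-4-one
Product: 17 5,7-dihydroxy-8-[5-hydroxy-2-(4-hydroxyphenyl)-7-methoxy-4-oxo-4H-chromen-6-yl]-2-(4-methoxyphenyl)-4H-chromen-4-one (target CNP0253922.0)
Conditions: H2 (1 atm), 10% Pd/C, THF–MeOH, rt
Reagents that add atoms: none
Why: Catalytic hydrogenolysis of the three aryl benzyl ethers, under which aryl methyl ethers and the cross-conjugated C2–C3 double bonds of both flavones persist at ambient pressure.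

**Compound list**
1 | acacetin (5,7-dihydroxy-4'-methoxyflavone) | COc1ccc(-c2cc(=O)c3c(O)cc(O)cc3o2)cc1 | starting material
2 | 5,7-bis(benzyloxy)-4'-methoxyflavone | COc1ccc(-c2cc(=O)c3c(OCc4ccccc4)cc(OCc4ccccc4)cc3o2)cc1 | intermediate
3 | 5,7-bis(benzyloxy)-8-iodo-4'-methoxyflavone | COc1ccc(-c2cc(=O)c3c(OCc4ccccc4)cc(OCc4ccccc4)c(I)c3o2)cc1 | intermediate
4 | phloroglucinol | Oc1cc(O)cc(O)c1 | starting material
5 | 1,3,5-tris(methoxymethoxy)benzene | COCOc1cc(OCOC)cc(OCOC)c1 | intermediate
6 | 2,4,6-tris(methoxymethoxy)phenyllithium | [Li]c1c(OCOC)cc(OCOC)cc1OCOC | intermediate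
7 | 2-[2,4,6-tris(methoxymethoxy)phenyl]-4,4,5,5-tetramethyl-1,3,2-dioxaborolane | COCOc1cc(OCOC)c(B2OC(C)(C)C(C)(C)O2)c(OCOC)c1 | intermediate
8 | 5,7-bis(benzyloxy)-4'-methoxy-8-[2,4,6-tris(methoxymethoxy)phenyl]flavone | COc1ccc(-c2cc(=O)c3c(OCc4ccccc4)cc(OCc4ccccc4)c(-c4c(OCOC)cc(OCOC)cc4OCOC)c3o2)cc1 | intermediate
9 | 5,7-bis(benzyloxy)-4'-methoxy-8-(2,4,6-trihydroxyphenyl)flavone | COc1ccc(-c2cc(=O)c3c(OCc4ccccc4)cc(OCc4ccccc4)c(-c4c(O)cc(O)cc4O)c3o2)cc1 | intermediate
10 | 4'-benzyloxyacetophenone | CC(=O)c1ccc(OCc2ccccc2)cc1 | starting material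
11 | diethyl carbonate | CCOC(=O)OCC | starting material
12 | ethyl 3-(4-benzyloxyphenyl)-3-oxopropanoate | CCOC(=O)CC(=O)c1ccc(OCc2ccccc2)cc1 | intermediate
13 | 4-benzyloxybenzoylketene | O=C=CC(=O)c1ccc(OCc2ccccc2)cc1 | intermediate
14 | 1-[3-(5,7-bis(benzyloxy)-4'-methoxyflavon-8-yl)-2,4,6-trihydroxyphenyl]-3-(4-benzyloxyphenyl)propane-1,3-dione | COc1ccc(-c2cc(=O)c3c(OCc4ccccc4)cc(OCc4ccccc4)c(-c4c(O)cc(O)c(C(=O)CC(=O)c5ccc(OCc6ccccc6)cc5)c4O)c3o2)cc1 | intermediate
15 | 5,7,4'''-tri-O-benzyl-7''-O-demethyl derivative of the target | COc1ccc(-c2cc(=O)c3c(OCc4ccccc4)cc(OCc4ccccc4)c(-c4c(O)cc5oc(-c6ccc(OCc7ccccc7)cc6)cc(=O)c5c4O)c3o2)cc1 | intermediate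
16 | 5,7,4'''-tri-O-benzyl derivative of the target | COc1ccc(-c2cc(=O)c3c(OCc4ccccc4)cc(OCc4ccccc4)c(-c4c(OC)cc5oc(-c6ccc(OCc7ccccc7)cc6)cc(=O)c5c4O)c3o2)cc1 | intermediate
17 | CNP0253922.0 (8,6''-linked biflavone; 5,7,5'',4'''-tetrahydroxy-4',7''-dimethoxy) | COc1ccc(-c2cc(=O)c3c(O)cc(O)c(-c4c(OC)cc5oc(-c6ccc(O)cc6)cc(=O)c5c4O)c3o2)cc1 | target

**Total step count:** 10
**Longest linear sequence:** 7 steps (steps 1, 2, 5, 6, 8, 9, 10 from acacetin; the phloroglucinol branch through steps 3 and 4 is equally long)

**Three steps most likely to fail**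

**Step 8.**
- What may go wrong: ring closure through the hindered hydroxyl beside the axis, which would erode the C6''/C8'' regioselectivity. Other risks are Pechmann-type closure if traces of acid are present, self-condensation of the ketene, and thermal migration or loss of benzyl groups.
- Fallback: it sets out from 3 and comes back at 17, and it fixes the linkage by the positions of halogen and boron instead of by a ring closure.
- Miyaura borylation of 3 (B2pin2, PdCl2(dppf), KOAc, dioxane, 90 °C) should give 5,7-bis(benzyloxy)-4'-methoxyflavone-8-boronic acid pinacol ester F1.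
- Commercial genkwanin F2 is benzylated at its only non-chelated hydroxyl (BnBr, K2CO3, acetone) to 4'-O-benzylgenkwanin F3.
- F3 is iodinated ortho to the free 5-OH (benzyltrimethylammonium dichloroiodate, CaCO3, CH2Cl2–MeOH) to 4'-O-benzyl-6-iodogenkwanin F4.
- F4 is benzylated at O5 (BnBr, K2CO3, DMF, 80 °C) to 5,4'-di-O-benzyl-6-iodogenkwanin F5.
- Suzuki–Miyaura coupling of F1 with F5 (Pd(OAc)2, SPhos, K3PO4, toluene–H2O, 100 °C) should give the 5,7,5'',4'''-tetra-O-benzyl derivative of the target F6. Hydrogenolysis under the conditions of step 10 then gives 17.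

**Step 5.**
- What may go wrong: protodeboronation of the doubly ortho-oxygenated boronate may outrun the slow transmetalation, and the iodide may be reductively deiodinated.
- Fallback: it sets out from 5 and comes back at 8, and it replaces boron, base and water by an organozinc partner.
- Lithiation as in step 4 gives 6, which ZnCl2 (THF, 0 °C) converts to 2,4,6-tris(methoxymethoxy)phenylzinc chloride F7.
- Negishi coupling of F7 with 3 (Pd2(dba)3, RuPhos (2-dicyclohexylphosphino-2',6'-diisopropoxybiphenyl), THF, 65 °C) should give 8.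

**Step 6.**
- What may go wrong: the freed phloroglucinol ring may be C-alkylated by the released C1 electrophile if the scavenger is too slow, or the triol may be oxidised by air. Partial loss of the peri 5-O-benzyl group is also possible, but would be harmless because a chelated 5-OH is a spectator in steps 8 and 9.
- Fallback: it sets out from 8 and comes back at 9, and it separates the C1 fragment physically before any phenol is unmasked.
- TMSOTf and 2,2'-bipyridyl in MeCN (0 °C to rt) exchange each aryl MOM ether for a silyl ether under non-acidic conditions. This gives 5,7-bis(benzyloxy)-4'-methoxy-8-[2,4,6-tris(trimethylsilyloxy)phenyl]flavone F8.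
- The methoxymethyl units leave as an N-(methoxymethyl)bipyridinium salt, which is precipitated with ether and filtered off.
- Methanolysis of F8 (MeOH, rt, argon) then gives 9.

**Further compounds**
F1 | step 8 | 5,7-bis(benzyloxy)-4'-methoxyflavone-8-boronic acid pinacol ester | COc1ccc(-c2cc(=O)c3c(OCc4ccccc4)cc(OCc4ccccc4)c(B4OC(C)(C)C(C)(C)O4)c3o2)cc1
F2 | step 8 | genkwanin (5,4'-dihydroxy-7-methoxyflavone, commercial) | COc1cc(O)c2c(=O)cc(-c3ccc(O)cc3)oc2c1
F3 | step 8 | 4'-O-benzylgenkwanin | COc1cc(O)c2c(=O)cc(-c3ccc(OCc4ccccc4)cc3)oc2c1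
F4 | step 8 | 4'-O-benzyl-6-iodogenkwanin | COc1cc2oc(-c3ccc(OCc4ccccc4)cc3)cc(=O)c2c(O)c1I
F5 | step 8 | 5,4'-di-O-benzyl-6-iodogenkwanin | COc1cc2oc(-c3ccc(OCc4ccccc4)cc3)cc(=O)c2c(OCc2ccccc2)c1I
F6 | step 8 | 5,7,5'',4'''-tetra-O-benzyl derivative of the target | COc1ccc(-c2cc(=O)c3c(OCc4ccccc4)cc(OCc4ccccc4)c(-c4c(OC)cc5oc(-c6ccc(OCc7ccccc7)cc6)cc(=O)c5c4OCc4ccccc4)c3o2)cc1
F7 | step 5 | 2,4,6-tris(methoxymethoxy)phenylzinc chloride | Cl[Zn]c1c(OCOC)cc(OCOC)cc1OCOC
F8 | step 6 | 5,7-bis(benzyloxy)-4'-methoxy-8-[2,4,6-tris(trimethylsilyloxy)phenyl]flavone | COc1ccc(-c2cc(=O)c3c(OCc4ccccc4)cc(OCc4ccccc4)c(-c4c(O[Si](C)(C)C)cc(O[Si](C)(C)C)cc4O[Si](C)(C)C)c3o2)cc1
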